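## The problem

Compound 34 is a C20 terpenoid acetate built on a trans-fused bicyclo[7.2.0]undecane. Ring A (cyclobutane C1–C9–C10–C11) shares the C1–C9 bond with ring B (nine-membered, C1 to C9). Ring B carries an exocyclic methylene on C8 and ring C, a trisubstituted trans-epoxide at C4–C5. Quaternary C11 holds a methyl group on the face of the C2 branch and, on the other face, ring D. Ring D is a 3,6-dihydro-1,2-dioxin-3-ol: its hemiketal carbon C12 is bonded to C11, and its second peroxy carbon C15 is quaternary (methyl and acetoxymethyl C16).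

Of the seven stereocentres, C1 and C9 must be set absolutely. They can then steer C11 (the two faces of ring A differ sterically) and C4/C5 (through the conformation of an E-configured ring B). C9 stays epimerisable while C8 is a carbonyl group, so the trans fusion is a thermodynamic matter. C12 is an equilibrating hemiketal. C15 lies five bonds from the nearest fixed centre, so it needs its own source of chirality and a stereospecific C–O–O bond formation.

The O–O bond will not survive hydrides, phosphines, low-valent metals or boranes. The epoxide, and the strained E-cycloalkene that precedes it, do not tolerate strong acid (transannular cyclisation). Rings D and C therefore come last.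

The feature that invites an unusual construction is ring A itself. C11 carries two carbons that can both start as esters (the methyl group and C12), and C9 carries an acyl carbon (C8). An NH placed between C1 and C11 turns ring A into a 4-acylpyrrolidine-2,2-dicarboxylate, the cycloadduct of an aminomalonate-derived azomethine ylide and an enone.

## Retrosynthesis

**34 to 33 (C4–O and C5–O).** The epoxide is removed first. It would not survive the acid used to build ring D, whereas the E-alkene of 33 is the most nucleophilic double bond in the molecule. The cut removes two stereocentres. The forward step must be chemoselective and must attack the outer face of the ring-B alkene.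

**33 to 32 to 29 (ring D: O–C12 and O–C15).** A cycloaddition of oxygen to a diene is ruled out because both diene termini would be fully substituted. Radical peroxidation offers no control at C15 and would also touch the other alkenes. The hemiketal bond is therefore cut to an open hydroperoxy enone, and the C15–O bond is traced to the E-configured epoxy enone 29, whose epoxide carbon has the opposite configuration. The E geometry is chosen on purpose: it keeps the carbonyl oxygen away from the epoxide. The forward reaction has to invert C15 cleanly, isomerise E to Z, and close. Acetylation of the primary alcohol of 32 gives 33.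

**29 to 24 + 27 (C12–C13).** This is the convergent cut. It separates the core aldehyde 24 from the four-carbon iodoalkene 27, which brings C15 from (S)-2-methylglycidol 25. Cutting C13=C14 instead would need a ketophosphonate on the core and one more step there. The forward steps are an alkenylchromium addition to give 28 and an oxidation.

**24 to 17 (substituents on C11).** The methyl group and C12 are traced to the two esters of 17. They differ only in their position relative to C2, so the less hindered ester (cis to H-1) must become C12 and the other the methyl group. Forward: selective mono-reduction (18), protection (19), reduction (20), mesylate (21), hydride displacement (22), unmasking (23), oxidation (24).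

**17 to 15 (C7–C8, ring B).** Closing ring B at the exocyclic carbon avoids forming the strained E-alkene in the ring-closing event, which metathesis at C4=C5 would require and would deliver as Z. It also gives the methylene group directly. The precursor 15 is an enol triflate with a terminal diene. The forward reaction is a hydroboration followed by an intramolecular alkyl–alkenyl cross-coupling at high dilution.

**15 to 11 (functional groups only).** The triflate comes from the methyl ketone, and the diene from the silyl ether through 12, 13 and 14.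

**11 to 9 (C1–C11, ring A).** Reinserting NH between C1 and C11 gives the trans pyrrolidine 9. The forward step must lose nitrogen with retention at C1 and C9, and must close the ring faster than the 1,4-biradical fragments.

**9 to 8 to 4 + 5 + 6 (C1–C9 and C10–C11).** The pyrrolidine is the cycloadduct of the ylide from aldehyde 4 and dimethyl aminomalonate 5 with but-3-en-2-one 6. The catalyst sets C1. The acetyl-bearing centre is then equilibrated to trans.

**4 to 1.** Aldehyde 4 carries C1–C6 with the E-alkene already in place. It comes from geraniol 1 by protection (2), epoxidation of the distal alkene (3) and cleavage.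

## Roads not taken

**Alternative 1:** The cut is a biomimetic double cyclisation. A class 1 diterpene synthase would ionise geranylgeranyl diphosphate A1 and form C10–C11 and then C1–C9, ending with loss of a proton to the exocyclic methylene of hydrocarbon A2.
- Merits: rings A and B, the trans fusion, C11, the E-alkene and the methylene all arise in one step from an achiral precursor. In step count to the carbon skeleton this road is clearly better than the chosen one.
- Weak points: it needs an enzyme of exactly this product specificity, and in the (1S,9R) series, which is antipodal to the common sesquiterpene of this skeleton. A2 arrives with no oxygen at all. C12 is an unactivated methylene next to a quaternary carbon, and it would have to be oxidised selectively in the presence of four alkenes before C16, the peroxide and the epoxide are addressed.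
- Comparison: the chosen plan delivers C12 already oxidised (it begins as an ester) and fixes the absolute configuration by a catalyst that can be bought in either form. It pays for this with length and with a key step that lacks close precedent.

**Alternative 2:** The cut is C10–C11, made by a 1,2-shift. A chiral palladium catalyst would ionise the allylic carbonate of cyclopropanol A3, and a ring bond would migrate to the methyl-bearing allyl terminus to give 2-methyl-2-vinylcyclobutanone A4.
- Merits: the quaternary centre C11 is created catalytically, enantioselectively and early, by a reaction type with good precedent. This is firmer ground than the late steric differentiation of two esters used here.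
- Weak points: A4 holds only C11. The C2 chain on C1 (the carbonyl carbon) and the C8 unit on C9 (its α-carbon) must then be added trans to each other and with control relative to C11, on a strained ketone that is awkward to enolise and to olefinate. The methyl and vinyl groups differ too little in size to make that control dependable.
- Comparison: the chosen plan forms C1 and C9 together with their substituents in one cycloaddition and lets C1 control C11. It has nothing as reliable as the ring expansion for the quaternary centre itself.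

**Alternative 3:** The cut is C9–C10, made by ring contraction. Photolysis of 2-diazocyclopentanone A5 in an alcohol would trigger a Wolff rearrangement, and the ketene would be trapped as the ester of cyclobutane A6, which base then equilibrates to trans.
- Merits: the contraction is one of the most dependable routes to cyclobutanes. The quaternary centre can be set on a five-membered ring, where stereocontrol is easier. The trans relationship is again thermodynamic. In reliability of the key step this road is better than the chosen one.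
- Weak points: A5 is a stereodefined cyclopentanone with a quaternary centre and three different appendages, and it needs a long linear preparation. C8 arrives as an ester that must still become the methylene-bearing carbon. The alkyne chain leaves the E-trisubstituted alkene of ring B to be built later.
- Comparison: the chosen plan assembles the ring-A precursor from three components in two steps and takes C1–C6, including the E-alkene, from geraniol. It has to set this brevity against the uncertainty of the nitrogen deletion.

Key step: step 6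

**Remarks on the chemistry (assumptions)**
- C12 is a hemiketal carbon that equilibrates through the open hydroperoxy enone. The configuration drawn in 34 is taken to be the more stable anomer (hydroxyl pseudo-axial, the C11 substituent pseudo-equatorial and trans to the acetoxymethyl group), and so to form under thermodynamic control.
- The sense of induction of the silver–phosphine catalyst with an alkyl aldimine of aminomalonate cannot be predicted with certainty. The ligand antipode that gives the (5S) adduct is to be used; (R) is written as the working choice.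
- Compounds 1, 5, 6 and 25 are taken as commercial.

## Route

Step 1
Reactants: 1 geraniol
Product: 2 tert-butyl{[(2E)-3,7-dimethylocta-2,6-dien-1-yl]oxy}diphenylsilane
Conditions: TBDPSCl, imidazole, CH2Cl2, 0 °C to rt
Reagents that add atoms: tert-butyl(chloro)diphenylsilane, CC(C)(C)[Si](Cl)(c1ccccc1)c1ccccc1
Why: Silylation of the primary allylic alcohol; the TBDPS ether is chosen because it should survive periodic acid, DBU and the trivalent iodine reagent in hot trifluoroethanol and is later removed by fluoride without touching the esters.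

Step 2
Reactants: 2 tert-butyl{[(2E)-3,7-dimethylocta-2,6-dien-1-yl]oxy}diphenylsilane
Product: 3 tert-butyl{[(2E)-5-(3,3-dimethyloxiran-2-yl)-3-methylpent-2-en-1-yl]oxy}diphenylsilane (racemic at the epoxide)
Conditions: mCPBA (1.0 equiv), NaHCO3, CH2Cl2, −20 to 0 °C
Reagents that add atoms: 3-chloroperbenzoic acid, O=C(OO)c1cccc(Cl)c1
Why: Prilezhaev epoxidation; the distal alkene is the more electron-rich one (the 2,3-alkene is deactivated by the allylic oxygen), so one equivalent of peracid should react there, and the stereocentre formed is destroyed in step 3.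

Step 3
Reactants: 3 tert-butyl{[(2E)-5-(3,3-dimethyloxiran-2-yl)-3-methylpent-2-en-1-yl]oxy}diphenylsilane
Product: 4 (4E)-6-[(tert-butyldiphenylsilyl)oxy]-4-methylhex-4-enal
Conditions: H5IO6, THF/H2O, 0 °C
Reagents that add atoms: none
Why: Periodic acid opens the epoxide to the glycol and cleaves it (Malaprade-type cleavage) to aldehyde 4 and acetone; the E-alkene and the silyl ether should be untouched.

Step 4
Reactants: 4 (4E)-6-[(tert-butyldiphenylsilyl)oxy]-4-methylhex-4-enal; 5 dimethyl aminomalonate hydrochloride; 6 but-3-en-2-one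
Product: 8 dimethyl (4S,5S)-4-acetyl-5-[(3E)-5-(tert-butyldiphenylsilyloxy)-3-methylpent-3-enyl]pyrrolidine-2,2-dicarboxylate (4,5-cis), via imine 7 (not isolated)
Conditions: Et3N, MgSO4, CH2Cl2, rt; then AgOAc (5 mol %), (R)-TF-BiphamPhos (5.5 mol %), Et3N (10 mol %), toluene, −20 °C
Reagents that add atoms: none
Why: Condensation gives aldimine 7, which AgOAc and Et3N convert into an N-metalated azomethine ylide; silver-catalysed asymmetric 1,3-dipolar cycloaddition ([3+2], stepwise Michael–Mannich) bonds the malonate carbon to the β-carbon of the enone and the imine carbon to its α-carbon. The chiral monovalent silver–phosphine complex selects the face of the imine carbon (C5, the future C1, S), and endo approach places the acetyl group cis to the C5 chain; that centre is corrected in step 5.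

Step 5
Reactants: 8 dimethyl (4S,5S)-4-acetyl-5-[(3E)-5-(tert-butyldiphenylsilyloxy)-3-methylpent-3-enyl]pyrrolidine-2,2-dicarboxylate
Product: 9 dimethyl (4R,5S)-4-acetyl-5-[(3E)-5-(tert-butyldiphenylsilyloxy)-3-methylpent-3-enyl]pyrrolidine-2,2-dicarboxylate (4,5-trans)
Conditions: DBU (0.3 equiv), toluene, rt
Reagents that add atoms: none
Why: Base-mediated epimerisation through the ketone enolate to the thermodynamically preferred 4,5-trans isomer; C4 (the future C9, R) is thus set under thermodynamic control by C5, which has no acidic hydrogen, and the aprotic medium disfavours retro-Mannich or retro-Michael opening.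

Step 6
Reactants: 9 dimethyl (4R,5S)-4-acetyl-5-[(3E)-5-(tert-butyldiphenylsilyloxy)-3-methylpent-3-enyl]pyrrolidine-2,2-dicarboxylate
Product: 11 dimethyl (2S,3R)-3-acetyl-2-[(3E)-5-(tert-butyldiphenylsilyloxy)-3-methylpent-3-enyl]cyclobutane-1,1-dicarboxylate (2,3-trans), via 1,1-diazene 10 (not isolated)
Conditions: PhI(OAc)2 (2.5 equiv), NH2CO2NH4 (8 equiv), CF3CH2OH, 80 °C
Reagents that add atoms: none
Why: Proposed new method: ammonia released from the carbamate and PhI(OAc)2 give an electrophilic iodonitrene that aminates the ring nitrogen of 9; a second equivalent of the trivalent iodine reagent oxidises the N-amino group to the 1,1-diazene 10, which loses N2 to a singlet 1,4-biradical (C11 stabilised by two esters, C1 a plain secondary radical) that recombines at once. The closest known reaction type is the iodonitrene-mediated, stereoretentive contraction of 2-aryl- and 2-ester-substituted pyrrolidines to cyclobutanes; dialkyl 1,1-diazenes generated by other means are known to close as well, though with more cleavage. Ring A is closed by radical-pair recombination at C1–C11 of the 1,4-biradical, a four-membered ring from a five-membered one without a radical chain. No stereocentre is created: C1 and C9 are carried over because the singlet pair should collapse faster than the C1–C9 bond rotates, and the trans arrangement is also the less crowded one in the product. The selectivity that matters is ring closure over β-scission of the C9–C10 bond (to dimethyl methylidenemalonate and an enone) and over tautomerisation of 10 to a hydrazone through H-1; the malonate terminus lowers the barrier to N2 loss, and the polar, weakly nucleophilic solvent favours the compact singlet pair. Any 2,3-cis cyclobutane arising from loss of configuration at C1 is a diastereomer and is to be removed by chromatography, not equilibrated, since epimerisation at C9 would turn it into the enantiomer of 11. The silyl ether, the trisubstituted alkene, the ketone and the esters are expected to be inert to the iodonitrene, which is consumed by the amine and by excess ammonia.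

Step 7
Reactants: 11 dimethyl (2S,3R)-3-acetyl-2-[(3E)-5-(tert-butyldiphenylsilyloxy)-3-methylpent-3-enyl]cyclobutane-1,1-dicarboxylate
Product: 12 dimethyl (2S,3R)-3-acetyl-2-[(3E)-5-hydroxy-3-methylpent-3-enyl]cyclobutane-1,1-dicarboxylate
Conditions: TBAF, AcOH, THF, 0 °C to rt
Reagents that add atoms: none
Why: Fluoride cleavage of the silyl ether; acetic acid buffers the medium so that the ketone and the malonate are not exposed to free alkoxide.

Step 8
Reactants: 12 dimethyl (2S,3R)-3-acetyl-2-[(3E)-5-hydroxy-3-methylpent-3-enyl]cyclobutane-1,1-dicarboxylate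
Product: 13 dimethyl (2S,3R)-3-acetyl-2-[(3E)-3-methyl-5-oxopent-3-enyl]cyclobutane-1,1-dicarboxylate
Conditions: MnO2, CH2Cl2, rt
Reagents that add atoms: none
Why: MnO2 oxidises only the allylic alcohol and should keep the E geometry of the enal.

Step 9
Reactants: 13 dimethyl (2S,3R)-3-acetyl-2-[(3E)-3-methyl-5-oxopent-3-enyl]cyclobutane-1,1-dicarboxylate
Product: 14 dimethyl (2S,3R)-3-acetyl-2-[(3E)-3-methylhexa-3,5-dienyl]cyclobutane-1,1-dicarboxylate
Conditions: Ph3PCH3Br (1.05 equiv), KOtBu, THF, −78 to 0 °C
Reagents that add atoms: methyltriphenylphosphonium bromide, C[P+](c1ccccc1)(c1ccccc1)c1ccccc1.[Br-]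
Why: Wittig methylenation; with one equivalent of ylide at low temperature the unhindered enal should react far faster than the methyl ketone, giving the terminal diene that supplies C7.

Step 10
Reactants: 14 dimethyl (2S,3R)-3-acetyl-2-[(3E)-3-methylhexa-3,5-dienyl]cyclobutane-1,1-dicarboxylate
Product: 15 dimethyl (2S,3R)-2-[(3E)-3-methylhexa-3,5-dienyl]-3-[1-(trifluoromethylsulfonyloxy)ethenyl]cyclobutane-1,1-dicarboxylate
Conditions: PhNTf2, KN(SiMe3)2 (added last), THF, −78 °C
Reagents that add atoms: N-phenylbis(trifluoromethanesulfonimide), O=S(=O)(N(c1ccccc1)S(=O)(=O)C(F)(F)F)C(F)(F)F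
Why: Kinetic deprotonation of the methyl ketone at the methyl group (the alternative enolate would be an exocyclic cyclobutylidene) and O-sulfonylation give the 1,1-disubstituted enol triflate; adding the base last traps the enolate before it can attack the cis ester in a Dieckmann reaction.

Step 11
Reactants: 15 dimethyl (2S,3R)-2-[(3E)-3-methylhexa-3,5-dienyl]-3-[1-(trifluoromethylsulfonyloxy)ethenyl]cyclobutane-1,1-dicarboxylate
Product: 17 dimethyl (1S,4E,9R)-4-methyl-8-methylidenebicyclo[7.2.0]undec-4-ene-11,11-dicarboxylate, via alkylborane 16 (not isolated)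
Conditions: 9-BBN (1.3 equiv), THF, 0 °C to rt; then Pd(dppf)Cl2 (10 mol %), AsPh3, Cs2CO3, DMF/THF/H2O, 50 °C, slow addition (final ca. 2 mM)
Reagents that add atoms: none
Why: 9-BBN should hydroborate only the terminal vinyl group of the diene, anti-Markovnikov, leaving the trisubstituted alkene and the electron-poor enol triflate alone; the alkylborane then undergoes intramolecular B-alkyl Suzuki–Miyaura coupling (oxidative addition of the triflate to zerovalent palladium, base-assisted transmetalation, reductive elimination). Ring B (nine-membered) is closed at C7–C8 by this sp3–sp2 coupling under high dilution, with the E-alkene and the trans fusion already in place and the exocyclic methylene formed directly.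

Step 12
Reactants: 17 dimethyl (1S,4E,9R)-4-methyl-8-methylidenebicyclo[7.2.0]undec-4-ene-11,11-dicarboxylate
Product: 18 methyl (1S,4E,9R,11R)-11-(hydroxymethyl)-4-methyl-8-methylidenebicyclo[7.2.0]undec-4-ene-11-carboxylate (hydroxymethyl cis to H-1)
Conditions: LiAlH(OtBu)3 (3 equiv), THF, 0 to 40 °C
Reagents that add atoms: none
Why: LiAlH(OtBu)3 is the usual reagent for mono-reduction of 2,2-disubstituted malonates to β-hydroxy esters, the alkoxide formed shielding the second ester. The bulky hydride should attack the pseudo-equatorial ester cis to H-1 and remote from the C2 methylene, so C11 is set by substrate control from C1.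

Step 13
Reactants: 18 methyl (1S,4E,9R,11R)-11-(hydroxymethyl)-4-methyl-8-methylidenebicyclo[7.2.0]undec-4-ene-11-carboxylate
Product: 19 methyl (1S,4E,9R,11R)-11-[(tert-butyldimethylsilyloxy)methyl]-4-methyl-8-methylidenebicyclo[7.2.0]undec-4-ene-11-carboxylate
Conditions: TBSCl, imidazole, DMF, rt
Reagents that add atoms: tert-butyl(chloro)dimethylsilane, CC(C)(C)[Si](C)(C)Cl
Why: Silyl protection of the future C12 alcohol so that it survives the two hydride steps that turn the other ester into the methyl group.

Step 14
Reactants: 19 methyl (1S,4E,9R,11R)-11-[(tert-butyldimethylsilyloxy)methyl]-4-methyl-8-methylidenebicyclo[7.2.0]undec-4-ene-11-carboxylate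
Product: 20 [(1S,4E,9R,11S)-11-[(tert-butyldimethylsilyloxy)methyl]-4-methyl-8-methylidenebicyclo[7.2.0]undec-4-en-11-yl]methanol
Conditions: LiAlH4, Et2O, 0 °C
Reagents that add atoms: none
Why: LiAlH4 reduces the remaining hindered ester to the primary alcohol; the isolated alkenes and the silyl ether are inert.

Step 15
Reactants: 20 [(1S,4E,9R,11S)-11-[(tert-butyldimethylsilyloxy)methyl]-4-methyl-8-methylidenebicyclo[7.2.0]undec-4-en-11-yl]methanol
Product: 21 [(1S,4E,9R,11R)-11-[(tert-butyldimethylsilyloxy)methyl]-4-methyl-8-methylidenebicyclo[7.2.0]undec-4-en-11-yl]methyl methanesulfonate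
Conditions: MsCl, Et3N, CH2Cl2, 0 °C
Reagents that add atoms: methanesulfonyl chloride, CS(=O)(=O)Cl
Why: Sulfonylation of the neopentyl alcohol under non-ionising conditions gives the leaving group for the hydride displacement.

Step 16
Reactants: 21 [(1S,4E,9R,11R)-11-[(tert-butyldimethylsilyloxy)methyl]-4-methyl-8-methylidenebicyclo[7.2.0]undec-4-en-11-yl]methyl methanesulfonate
Product: 22 tert-butyl{[(1S,4E,9R,11S)-4,11-dimethyl-8-methylidenebicyclo[7.2.0]undec-4-en-11-yl]methoxy}dimethylsilane
Conditions: LiEt3BH (5 equiv), THF, 65 °C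
Reagents that add atoms: none
Why: SN2 displacement of the neopentyl mesylate by the strongly nucleophilic hydride LiEt3BH gives the C11 methyl group; an ionic hydride is chosen because a cyclobutylcarbinyl cation would ring-expand and a cyclobutylcarbinyl radical would ring-open.

Step 17
Reactants: 22 tert-butyl{[(1S,4E,9R,11S)-4,11-dimethyl-8-methylidenebicyclo[7.2.0]undec-4-en-11-yl]methoxy}dimethylsilane
Product: 23 [(1S,4E,9R,11S)-4,11-dimethyl-8-methylidenebicyclo[7.2.0]undec-4-en-11-yl]methanol
Conditions: TBAF, THF, rt
Reagents that add atoms: none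
Why: Fluoride desilylation frees the C12 alcohol.

Step 18
Reactants: 23 [(1S,4E,9R,11S)-4,11-dimethyl-8-methylidenebicyclo[7.2.0]undec-4-en-11-yl]methanol
Product: 24 (1S,4E,9R,11S)-4,11-dimethyl-8-methylidenebicyclo[7.2.0]undec-4-ene-11-carbaldehyde
Conditions: Dess–Martin periodinane, NaHCO3, CH2Cl2, 0 °C to rt
Reagents that add atoms: none
Why: Dess–Martin oxidation to the neopentyl aldehyde, which cannot enolise and so cannot epimerise.

Step 19
Reactants: 25 (2S)-(2-methyloxiran-2-yl)methanol
Product: 27 (2S)-2-[(E)-2-iodoethenyl]-2-methyloxirane, via epoxy aldehyde 26 (not isolated)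
Conditions: (COCl)2, DMSO, Et3N, CH2Cl2, −78 °C; crude solution then CrCl2 (6 equiv), CHI3 (2 equiv), THF, 0 °C
Reagents that add atoms: iodoform, IC(I)I
Why: Swern oxidation gives the volatile epoxy aldehyde, used as a crude solution; Takai olefination (gem-dichromium reagent from CHI3 and divalent chromium) gives the E-iodoalkene, strongly favoured for α-quaternary aldehydes. The stereocentre is not touched; its descriptor changes only through the priority rules.

Step 20
Reactants: 24 (1S,4E,9R,11S)-4,11-dimethyl-8-methylidenebicyclo[7.2.0]undec-4-ene-11-carbaldehyde; 27 (2S)-2-[(E)-2-iodoethenyl]-2-methyloxirane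
Product: 28 (2E)-1-[(1S,4E,9R,11S)-4,11-dimethyl-8-methylidenebicyclo[7.2.0]undec-4-en-11-yl]-3-[(2S)-2-methyloxiran-2-yl]prop-2-en-1-ol (both C12 epimers)
Conditions: CrCl2 (6 equiv), NiCl2 (2 mol %), DMSO, rt
Reagents that add atoms: none
Why: Nozaki–Hiyama–Kishi coupling: the NiCl2-catalysed alkenylchromium reagent adds to the hindered aldehyde with retention of the E geometry and tolerates the epoxide and the alkenes. The carbinol mixture is of no consequence because C12 is oxidised next, and the E geometry keeps the alkoxide away from the epoxide.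

Step 21
Reactants: 28 (2E)-1-[(1S,4E,9R,11S)-4,11-dimethyl-8-methylidenebicyclo[7.2.0]undec-4-en-11-yl]-3-[(2S)-2-methyloxiran-2-yl]prop-2-en-1-ol
Product: 29 (2E)-1-[(1S,4E,9R,11S)-4,11-dimethyl-8-methylidenebicyclo[7.2.0]undec-4-en-11-yl]-3-[(2S)-2-methyloxiran-2-yl]prop-2-en-1-one
Conditions: Dess–Martin periodinane, NaHCO3, CH2Cl2, 0 °C
Reagents that add atoms: none
Why: Buffered Dess–Martin oxidation of the allylic alcohol gives the E-configured γ,δ-epoxy enone without opening the epoxide.

Step 22
Reactants: 29 (2E)-1-[(1S,4E,9R,11S)-4,11-dimethyl-8-methylidenebicyclo[7.2.0]undec-4-en-11-yl]-3-[(2S)-2-methyloxiran-2-yl]prop-2-en-1-one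
Product: 32 (3R,6R)-3-[(1S,4E,9R,11S)-4,11-dimethyl-8-methylidenebicyclo[7.2.0]undec-4-en-11-yl]-6-(hydroxymethyl)-6-methyl-3,6-dihydro-1,2-dioxin-3-ol, via E-hydroperoxide 30 (not isolated), via Z-hydroperoxide 31 (not isolated)
Conditions: H2O2 (anhydrous, Et2O, 20 equiv), camphorsulfonic acid (10 mol %), 0 °C; NaHCO3 wash; then hν (350 nm), MeCN, 0 °C
Reagents that add atoms: hydrogen peroxide, OO
Why: Acid-catalysed perhydrolysis of a 2,2-disubstituted epoxide: H2O2 should attack the tertiary allylic carbon C15 with inversion (borderline SN2; the electron-poor enone discourages ionisation and the E geometry keeps the carbonyl oxygen from participating), turning the (S)-epoxide into the (15R)-hydroperoxide 30. Irradiation in the n–π* band isomerises the enone (E/Z photoisomerisation), and the Z isomer 31 is withdrawn by 6-exo-trig addition of the hydroperoxide to the C12 carbonyl, which closes ring D. C12 settles as the more stable anomer by reversible ring opening.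

Step 23
Reactants: 32 (3R,6R)-3-[(1S,4E,9R,11S)-4,11-dimethyl-8-methylidenebicyclo[7.2.0]undec-4-en-11-yl]-6-(hydroxymethyl)-6-methyl-3,6-dihydro-1,2-dioxin-3-ol
Product: 33 (3R,6R)-6-(acetoxymethyl)-3-[(1S,4E,9R,11S)-4,11-dimethyl-8-methylidenebicyclo[7.2.0]undec-4-en-11-yl]-6-methyl-3,6-dihydro-1,2-dioxin-3-ol
Conditions: Ac2O (1.2 equiv), pyridine, CH2Cl2, 0 °C
Reagents that add atoms: acetic anhydride, CC(=O)OC(C)=O
Why: Selective acetylation of the primary alcohol; the tertiary hemiketal hydroxyl is far less reactive and the peroxide oxygens are tied up in the ring.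

Step 24
Reactants: 33 (3R,6R)-6-(acetoxymethyl)-3-[(1S,4E,9R,11S)-4,11-dimethyl-8-methylidenebicyclo[7.2.0]undec-4-en-11-yl]-6-methyl-3,6-dihydro-1,2-dioxin-3-ol
Product: 34 (3R,6R)-6-(acetoxymethyl)-3-[(1S,4S,5S,9R,11S)-4,5-epoxy-4,11-dimethyl-8-methylidenebicyclo[7.2.0]undecan-11-yl]-6-methyl-3,6-dihydro-1,2-dioxin-3-ol (CNP0169860.1)
Conditions: mCPBA (1.05 equiv), NaHCO3, CH2Cl2, −20 to 0 °C
Reagents that add atoms: 3-chloroperbenzoic acid, O=C(OO)c1cccc(Cl)c1
Why: Prilezhaev epoxidation: the strained E-trisubstituted alkene of ring B is by far the most nucleophilic double bond (the exocyclic methylene and the electron-poor dioxin alkene are slower). The peracid should attack the exposed outer face in the preferred ring-B conformation, the bias that gives the natural oxide in the parent sesquiterpene series, here in its mirror image, and so give 4S,5S.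

## Compound list

1 | geraniol, (2E)-3,7-dimethylocta-2,6-dien-1-ol | CC(C)=CCC/C(C)=C/CO | starting material
2 | tert-butyl{[(2E)-3,7-dimethylocta-2,6-dien-1-yl]oxy}diphenylsilane | CC(C)=CCC/C(C)=C/CO[Si](c1ccccc1)(c1ccccc1)C(C)(C)C | intermediate
3 | tert-butyl{[(2E)-5-(3,3-dimethyloxiran-2-yl)-3-methylpent-2-en-1-yl]oxy}diphenylsilane (racemic epoxide) | CC1(C)OC1CC/C(C)=C/CO[Si](c1ccccc1)(c1ccccc1)C(C)(C)C | intermediate
4 | (4E)-6-[(tert-butyldiphenylsilyl)oxy]-4-methylhex-4-enal | O=CCC/C(C)=C/CO[Si](c1ccccc1)(c1ccccc1)C(C)(C)C | intermediate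
5 | dimethyl aminomalonate hydrochloride | COC(=O)C(N)C(=O)OC.Cl | starting material
6 | but-3-en-2-one | CC(=O)C=C | starting material
7 | dimethyl 2-{[(4E)-6-(tert-butyldiphenylsilyloxy)-4-methylhex-4-enylidene]amino}malonate | COC(=O)C(N=CCC/C(C)=C/CO[Si](c1ccccc1)(c1ccccc1)C(C)(C)C)C(=O)OC | intermediate (not isolated)
8 | dimethyl (4S,5S)-4-acetyl-5-[(3E)-5-(tert-butyldiphenylsilyloxy)-3-methylpent-3-enyl]pyrrolidine-2,2-dicarboxylate (4,5-cis) | COC(=O)C1(C(=O)OC)C[C@H](C(C)=O)[C@H](CC/C(C)=C/CO[Si](c2ccccc2)(c2ccccc2)C(C)(C)C)N1 | intermediate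
9 | dimethyl (4R,5S)-4-acetyl-5-[(3E)-5-(tert-butyldiphenylsilyloxy)-3-methylpent-3-enyl]pyrrolidine-2,2-dicarboxylate (4,5-trans) | COC(=O)C1(C(=O)OC)C[C@@H](C(C)=O)[C@H](CC/C(C)=C/CO[Si](c2ccccc2)(c2ccccc2)C(C)(C)C)N1 | intermediate
10 | 1,1-diazene (N-nitrene) of pyrrolidine 9 | COC(=O)C1(C(=O)OC)C[C@@H](C(C)=O)[C@H](CC/C(C)=C/CO[Si](c2ccccc2)(c2ccccc2)C(C)(C)C)[N+]1=[N-] | intermediate (not isolated)
11 | dimethyl (2S,3R)-3-acetyl-2-[(3E)-5-(tert-butyldiphenylsilyloxy)-3-methylpent-3-enyl]cyclobutane-1,1-dicarboxylate (2,3-trans) | COC(=O)C1(C(=O)OC)C[C@@H](C(C)=O)[C@@H]1CC/C(C)=C/CO[Si](c1ccccc1)(c1ccccc1)C(C)(C)C | intermediate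
12 | dimethyl (2S,3R)-3-acetyl-2-[(3E)-5-hydroxy-3-methylpent-3-enyl]cyclobutane-1,1-dicarboxylate | COC(=O)C1(C(=O)OC)C[C@@H](C(C)=O)[C@@H]1CC/C(C)=C/CO | intermediate
13 | dimethyl (2S,3R)-3-acetyl-2-[(3E)-3-methyl-5-oxopent-3-enyl]cyclobutane-1,1-dicarboxylate | COC(=O)C1(C(=O)OC)C[C@@H](C(C)=O)[C@@H]1CC/C(C)=C/C=O | intermediate
14 | dimethyl (2S,3R)-3-acetyl-2-[(3E)-3-methylhexa-3,5-dienyl]cyclobutane-1,1-dicarboxylate | COC(=O)C1(C(=O)OC)C[C@@H](C(C)=O)[C@@H]1CC/C(C)=C/C=C | intermediate
15 | dimethyl (2S,3R)-2-[(3E)-3-methylhexa-3,5-dienyl]-3-[1-(trifluoromethylsulfonyloxy)ethenyl]cyclobutane-1,1-dicarboxylate | COC(=O)C1(C(=O)OC)C[C@@H](C(=C)OS(=O)(=O)C(F)(F)F)[C@@H]1CC/C(C)=C/C=C | intermediate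
16 | B-alkyl-9-borabicyclo[3.3.1]nonane from 15 (boron on C7) | COC(=O)C1(C(=O)OC)C[C@@H](C(=C)OS(=O)(=O)C(F)(F)F)[C@@H]1CC/C(C)=C/CCB1C2CCCC1CCC2 | intermediate (not isolated)
17 | dimethyl (1S,4E,9R)-4-methyl-8-methylidenebicyclo[7.2.0]undec-4-ene-11,11-dicarboxylate | C=C1CC/C=C(\C)CC[C@H]2[C@H]1CC2(C(=O)OC)C(=O)OC | intermediate
18 | methyl (1S,4E,9R,11R)-11-(hydroxymethyl)-4-methyl-8-methylidenebicyclo[7.2.0]undec-4-ene-11-carboxylate | C=C1CC/C=C(\C)CC[C@H]2[C@H]1C[C@]2(C(=O)OC)CO | intermediate
19 | methyl (1S,4E,9R,11R)-11-[(tert-butyldimethylsilyloxy)methyl]-4-methyl-8-methylidenebicyclo[7.2.0]undec-4-ene-11-carboxylate | C=C1CC/C=C(\C)CC[C@H]2[C@H]1C[C@]2(C(=O)OC)CO[Si](C)(C)C(C)(C)C | intermediate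
20 | [(1S,4E,9R,11S)-11-[(tert-butyldimethylsilyloxy)methyl]-4-methyl-8-methylidenebicyclo[7.2.0]undec-4-en-11-yl]methanol | C=C1CC/C=C(\C)CC[C@H]2[C@H]1C[C@]2(CO)CO[Si](C)(C)C(C)(C)C | intermediate
21 | [(1S,4E,9R,11R)-11-[(tert-butyldimethylsilyloxy)methyl]-4-methyl-8-methylidenebicyclo[7.2.0]undec-4-en-11-yl]methyl methanesulfonate | C=C1CC/C=C(\C)CC[C@H]2[C@H]1C[C@]2(COS(C)(=O)=O)CO[Si](C)(C)C(C)(C)C | intermediate
22 | tert-butyl{[(1S,4E,9R,11S)-4,11-dimethyl-8-methylidenebicyclo[7.2.0]undec-4-en-11-yl]methoxy}dimethylsilane | C=C1CC/C=C(\C)CC[C@H]2[C@H]1C[C@]2(C)CO[Si](C)(C)C(C)(C)C | intermediate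
23 | [(1S,4E,9R,11S)-4,11-dimethyl-8-methylidenebicyclo[7.2.0]undec-4-en-11-yl]methanol | C=C1CC/C=C(\C)CC[C@H]2[C@H]1C[C@]2(C)CO | intermediate
24 | (1S,4E,9R,11S)-4,11-dimethyl-8-methylidenebicyclo[7.2.0]undec-4-ene-11-carbaldehyde | C=C1CC/C=C(\C)CC[C@H]2[C@H]1C[C@]2(C)C=O | intermediate
25 | (2S)-(2-methyloxiran-2-yl)methanol, (S)-2-methylglycidol | C[C@]1(CO)CO1 | starting material
26 | (2R)-2-methyloxirane-2-carbaldehyde | C[C@]1(C=O)CO1 | intermediate (not isolated)
27 | (2S)-2-[(E)-2-iodoethenyl]-2-methyloxirane | C[C@]1(/C=C/I)CO1 | intermediate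
28 | (2E)-1-[(1S,4E,9R,11S)-4,11-dimethyl-8-methylidenebicyclo[7.2.0]undec-4-en-11-yl]-3-[(2S)-2-methyloxiran-2-yl]prop-2-en-1-ol (both C12 epimers) | C=C1CC/C=C(\C)CC[C@H]2[C@H]1C[C@]2(C)C(O)/C=C/[C@@]1(C)CO1 | intermediate
29 | (2E)-1-[(1S,4E,9R,11S)-4,11-dimethyl-8-methylidenebicyclo[7.2.0]undec-4-en-11-yl]-3-[(2S)-2-methyloxiran-2-yl]prop-2-en-1-one | C=C1CC/C=C(\C)CC[C@H]2[C@H]1C[C@]2(C)C(=O)/C=C/[C@@]1(C)CO1 | intermediate
30 | (2E,4R)-1-[(1S,4E,9R,11S)-4,11-dimethyl-8-methylidenebicyclo[7.2.0]undec-4-en-11-yl]-4-hydroperoxy-5-hydroxy-4-methylpent-2-en-1-one | C=C1CC/C=C(\C)CC[C@H]2[C@H]1C[C@]2(C)C(=O)/C=C/[C@](C)(CO)OO | intermediate (not isolated)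
31 | (2Z,4R)-1-[(1S,4E,9R,11S)-4,11-dimethyl-8-methylidenebicyclo[7.2.0]undec-4-en-11-yl]-4-hydroperoxy-5-hydroxy-4-methylpent-2-en-1-one | C=C1CC/C=C(\C)CC[C@H]2[C@H]1C[C@]2(C)C(=O)/C=C\[C@](C)(CO)OO | intermediate (not isolated)
32 | (3R,6R)-3-[(1S,4E,9R,11S)-4,11-dimethyl-8-methylidenebicyclo[7.2.0]undec-4-en-11-yl]-6-(hydroxymethyl)-6-methyl-3,6-dihydro-1,2-dioxin-3-ol | C=C1CC/C=C(\C)CC[C@H]2[C@H]1C[C@]2(C)[C@@]1(O)C=C[C@](C)(CO)OO1 | intermediate
33 | (3R,6R)-6-(acetoxymethyl)-3-[(1S,4E,9R,11S)-4,11-dimethyl-8-methylidenebicyclo[7.2.0]undec-4-en-11-yl]-6-methyl-3,6-dihydro-1,2-dioxin-3-ol | C=C1CC/C=C(\C)CC[C@H]2[C@H]1C[C@]2(C)[C@@]1(O)C=C[C@](C)(COC(C)=O)OO1 | intermediate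
34 | (3R,6R)-6-(acetoxymethyl)-3-[(1S,4S,5S,9R,11S)-4,5-epoxy-4,11-dimethyl-8-methylidenebicyclo[7.2.0]undecan-11-yl]-6-methyl-3,6-dihydro-1,2-dioxin-3-ol | C=C1CC[C@@H]2O[C@@]2(C)CC[C@H]2[C@H]1C[C@]2(C)[C@@]1(O)C=C[C@](C)(COC(C)=O)OO1 | target

## Step count and least certain steps

Total: 24 steps. Longest linear sequence: 23 steps (steps 1–18 and 20–24, from geraniol 1); step 19 is a one-step branch from 25.

**Step 6 (key step, proposed new method).**
- What may go wrong: fragmentation of the 1,4-biradical by β-scission of C9–C10 (a retro-[2+2] giving two stable alkenes) is the most likely failure, because the C1 terminus is an unstabilised secondary radical. Tautomerisation of the 1,1-diazene through H-1 and slow amination of the hindered, electron-poor nitrogen are further ways to lose material. Partial rotation before closure would erode configuration at C1.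
- Fallback (known chemistry, no biradical; sets out from 4, returns at 11): an Evans boron aldol reaction of aldehyde 4 with (4S)-4-benzyl-3-[(E)-but-2-enoyl]-1,3-oxazolidin-2-one (Bu2BOTf, iPr2NEt, CH2Cl2, −78 °C; the dienolate reacts at its α-carbon) would give the syn aldol (4S)-4-benzyl-3-[(2S,3R,6E)-8-(tert-butyldiphenylsilyloxy)-2-ethenyl-3-hydroxy-6-methyloct-6-enoyl]-1,3-oxazolidin-2-one F1. LiBH4 would release (2R,3R,6E)-8-(tert-butyldiphenylsilyloxy)-2-ethenyl-6-methyloct-6-ene-1,3-diol F2, and SO2Cl2/Et3N at −78 °C would convert it into the cyclic sulfate (4R,5R)-4-[(3E)-5-(tert-butyldiphenylsilyloxy)-3-methylpent-3-enyl]-5-ethenyl-1,3,2-dioxathiane 2,2-dioxide F3. Dimethyl malonate with two equivalents of NaH in DME would alkylate first at the primary carbon (the future C10) and then, 4-exo-tet with inversion, at the secondary carbon (the future C1). This gives dimethyl (2S,3S)-3-ethenyl-2-[(3E)-5-(tert-butyldiphenylsilyloxy)-3-methylpent-3-enyl]cyclobutane-1,1-dicarboxylate F4, which is already trans. Tsuji–Wacker oxidation of the vinyl group (PdCl2, CuCl, O2, DMF/H2O) returns to 11.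

**Step 22.**
- What may go wrong: attack of the peroxide at the primary epoxide carbon, or partial ionisation at C15 with loss of configuration, would spoil the only stereocentre that the core cannot correct. The acid may also trigger transannular reaction of the strained ring-B alkene. During irradiation, O–O homolysis or energy transfer to the ring-B alkene may compete with the enone isomerisation.
- Fallback (sets out from 29, returns at 34; gives up control at C15): SmI2 (THF/MeOH, −78 °C) would open the epoxide of 29 reductively to (3E)-1-[(1S,4E,9R,11S)-4,11-dimethyl-8-methylidenebicyclo[7.2.0]undec-4-en-11-yl]-5-hydroxy-4-methylpent-3-en-1-one F7, and acetylation would give its acetate F8. mCPBA would then epoxidise ring B first, giving the 4,5-epoxide F9, so that no alkene more reactive than the side-chain one remains. Photooxygenation (O2, tetraphenylporphyrin, visible light; Schenck ene reaction with abstraction of the activated H-13) would give the E-hydroperoxy enone F10 as both C15 epimers. Irradiation at 350 nm would close it to 34 together with its 12,15-diastereomer F11. The two are diastereomers and would have to be separated.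

**Step 11.**
- What may go wrong: intermolecular coupling and protodeboronation may outrun closure of the strained nine-membered ring, and hydroboration of the diene may not be fully regioselective.
- Fallback (sets out from 12, returns at 17): CBr4/PPh3 would convert alcohol 12 into dimethyl (2S,3R)-3-acetyl-2-[(3E)-5-bromo-3-methylpent-3-enyl]cyclobutane-1,1-dicarboxylate F5. KN(SiMe3)2 at high dilution would close ring B at C6–C7 by intramolecular alkylation of the kinetic methyl enolate, giving dimethyl (1S,4E,9R)-4-methyl-8-oxobicyclo[7.2.0]undec-4-ene-11,11-dicarboxylate F6. Wittig methylenation (Ph3PCH3Br, KOtBu) of the ring ketone gives 17.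

**Step 12.**
- What may go wrong: insufficient discrimination between the two diastereotopic esters, or over-reduction to the diol, would scramble C11.
- Fallback (sets out from 17, returns at 20): LiAlH4 would reduce both esters to [(1S,4E,9R)-4-methyl-8-methylidenebicyclo[7.2.0]undec-4-ene-11,11-diyl]dimethanol F12. The differentiation is then made at the alcohol stage by mono-silylation of the less hindered hydroxymethyl group (TBSCl, 1 equiv, imidazole, −20 °C).

Further compounds

F1 | step 6 | (4S)-4-benzyl-3-[(2S,3R,6E)-8-(tert-butyldiphenylsilyloxy)-2-ethenyl-3-hydroxy-6-methyloct-6-enoyl]-1,3-oxazolidin-2-one | O=C1OC[C@H](Cc2ccccc2)N1C(=O)[C@@H](C=C)[C@H](O)CC/C(C)=C/CO[Si](c1ccccc1)(c1ccccc1)C(C)(C)C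
F2 | step 6 | (2R,3R,6E)-8-(tert-butyldiphenylsilyloxy)-2-ethenyl-6-methyloct-6-ene-1,3-diol | OC[C@@H](C=C)[C@H](O)CC/C(C)=C/CO[Si](c1ccccc1)(c1ccccc1)C(C)(C)C
F3 | step 6 | (4R,5R)-4-[(3E)-5-(tert-butyldiphenylsilyloxy)-3-methylpent-3-enyl]-5-ethenyl-1,3,2-dioxathiane 2,2-dioxide | O=S1(=O)OC[C@@H](C=C)[C@@H](CC/C(C)=C/CO[Si](c2ccccc2)(c2ccccc2)C(C)(C)C)O1
F4 | step 6 | dimethyl (2S,3S)-3-ethenyl-2-[(3E)-5-(tert-butyldiphenylsilyloxy)-3-methylpent-3-enyl]cyclobutane-1,1-dicarboxylate (2,3-trans) | COC(=O)C1(C(=O)OC)C[C@@H](C=C)[C@@H]1CC/C(C)=C/CO[Si](c1ccccc1)(c1ccccc1)C(C)(C)C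
F5 | step 11 | dimethyl (2S,3R)-3-acetyl-2-[(3E)-5-bromo-3-methylpent-3-enyl]cyclobutane-1,1-dicarboxylate | COC(=O)C1(C(=O)OC)C[C@@H](C(C)=O)[C@@H]1CC/C(C)=C/CBr
F6 | step 11 | dimethyl (1S,4E,9R)-4-methyl-8-oxobicyclo[7.2.0]undec-4-ene-11,11-dicarboxylate | O=C1CC/C=C(\C)CC[C@H]2[C@H]1CC2(C(=O)OC)C(=O)OC
F7 | step 22 | (3E)-1-[(1S,4E,9R,11S)-4,11-dimethyl-8-methylidenebicyclo[7.2.0]undec-4-en-11-yl]-5-hydroxy-4-methylpent-3-en-1-one | C=C1CC/C=C(\C)CC[C@H]2[C@H]1C[C@]2(C)C(=O)C/C=C(\C)CO
F8 | step 22 | (2E)-5-[(1S,4E,9R,11S)-4,11-dimethyl-8-methylidenebicyclo[7.2.0]undec-4-en-11-yl]-2-methyl-5-oxopent-2-enyl acetate | C=C1CC/C=C(\C)CC[C@H]2[C@H]1C[C@]2(C)C(=O)C/C=C(\C)COC(C)=O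
F9 | step 22 | (2E)-5-[(1S,4S,5S,9R,11S)-4,5-epoxy-4,11-dimethyl-8-methylidenebicyclo[7.2.0]undecan-11-yl]-2-methyl-5-oxopent-2-enyl acetate | C=C1CC[C@@H]2O[C@@]2(C)CC[C@H]2[C@H]1C[C@]2(C)C(=O)C/C=C(\C)COC(C)=O
F10 | step 22 | (3E)-5-[(1S,4S,5S,9R,11S)-4,5-epoxy-4,11-dimethyl-8-methylidenebicyclo[7.2.0]undecan-11-yl]-2-hydroperoxy-2-methyl-5-oxopent-3-enyl acetate (both C15 epimers) | C=C1CC[C@@H]2O[C@@]2(C)CC[C@H]2[C@H]1C[C@]2(C)C(=O)/C=C/C(C)(COC(C)=O)OO
F11 | step 22 | (3S,6S)-6-(acetoxymethyl)-3-[(1S,4S,5S,9R,11S)-4,5-epoxy-4,11-dimethyl-8-methylidenebicyclo[7.2.0]undecan-11-yl]-6-methyl-3,6-dihydro-1,2-dioxin-3-ol (12,15-diastereomer of 34) | C=C1CC[C@@H]2O[C@@]2(C)CC[C@H]2[C@H]1C[C@]2(C)[C@]1(O)C=C[C@@](C)(COC(C)=O)OO1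
F12 | step 12 | [(1S,4E,9R)-4-methyl-8-methylidenebicyclo[7.2.0]undec-4-ene-11,11-diyl]dimethanol | C=C1CC/C=C(\C)CC[C@H]2[C@H]1CC2(CO)CO
A1 | alternative 1 | geranylgeranyl diphosphate | CC(C)=CCC/C(C)=C/CC/C(C)=C/CC/C(C)=C/COP(=O)(O)OP(=O)(O)O
A2 | alternative 1 | bicyclic diterpene hydrocarbon with rings A and B and a homoprenyl chain on C11 | C=C1CC/C=C(\C)CC[C@H]2[C@H]1C[C@]2(C)CCC=C(C)C
A3 | alternative 2 | (2E)-3-(1-hydroxycyclopropyl)but-2-enyl methyl carbonate | COC(=O)OC/C=C(\C)C1(O)CC1
A4 | alternative 2 | 2-methyl-2-vinylcyclobutanone (single enantiomer) | C=C[C@@]1(C)CCC1=O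
A5 | alternative 3 | 2-diazo-4-(dimethoxymethyl)-4-methyl-3-[4-(trimethylsilyl)but-3-ynyl]cyclopentanone | [N-]=[N+]=C1C(=O)C[C@](C)(C(OC)OC)[C@H]1CCC#C[Si](C)(C)C
A6 | alternative 3 | methyl 3-(dimethoxymethyl)-3-methyl-2-[4-(trimethylsilyl)but-3-ynyl]cyclobutanecarboxylate | COC(=O)[C@@H]1C[C@](C)(C(OC)OC)[C@H]1CCC#C[Si](C)(C)C
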